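The data stem from a simulated flask on assumed constants; the scatter is artificial.

Start from the rate. In the amber flask nucleophile is fed (semi-batch) to electrophile, each turnover sets acid free, and free base can take that acid up.

the same everywhere: electrophile 0.30 M

|  | nucleophile | free base | remark | time |
|---|---|---|---|---|
| amber | 0.45 M (fed, over 2.5 min) | 0.15 M | the very flask that is asked about, followed so far |  |
| blue | 0.30 M (fed, over 2.5 min) | 0.15 M | run made earlier |  |
| flask | 0.450 M (fed, over 2.5 min) | 0.150 M |  | 2.5 min |

- amber (time / s: electrophile / %, target / %): 10.0: 99, 1; 12.0: 99, 0; 15.0: 99, 1; 20.0: 97, 0; 25.0: 98, 1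
- blue (time / min: electrophile / %, target / %): 0.167: 98, 2; 0.417: 98, 2; 0.667: 96, 5; 1.00: 87, 9; 1.50: 80, 22; 2.00: 68, 32; 2.50: 58, 40

(each reading ± 2 percentage points)

- part of the electrophile that has reacted at 2.5 min
- share of the unused nucleophile that is free and not bound as protonated nucleophile, at 2.5 min

- the numbers in the tables scatter with a standard deviation of 2 percentage points
- steps under discussion: nucleophile + acid set free <-> protonated nucleophile; electrophile + nucleophile -> acid set free + target; acid set free + free base <-> salt of the base
- the earlier runs do not show how much of nucleophile is bound; that part of a forecast is a guess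

Amber's readings are too early to show a rate, so read it from blue. Between 1.50 min and 2.50 min, averaging electrophile lost and target gained gives 0.0600 M min⁻¹. Divide by what stood at 2.00 min to get a reading of the rate constant, k = 0.0340 M⁻¹ s⁻¹.

Define the cover rate r_c as the mean turnover rate at which the acid set free just equals the free base charged when dosing ends, r_c = 0.0600 M min⁻¹.

Now slow amber step by step. With its whole charge present at once it would run at 0.276 M min⁻¹. Dosing gives a factor 0.5 on average. By its readings blue used 41.0% of both charges and, beyond dosing, kept a factor 0.535. Blue's two charges are equal, so as an estimate give each reagent the square root of that factor, which makes the slowing 0.655 times the share used. Test amber at the crossing itself, where acid set free equals the base charged: electrophile then gives a factor 0.673 and nucleophile 0.782. The mean rate is still 0.0725 M min⁻¹, faster than r_c, so amber should pass the crossing before the end. I therefore expect a conversion between 50.0% and 60.4%. At that upper end, putting the acid beyond the base charged on nucleophile, I reckon 88.4% of the unused nucleophile free.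

The forecast says 54% reacted, inside my range, and 85% free, less than my figure, the latter, in its words, “which is a guess”.

The amber flask gives 55.4% reacted and 92.6% of its unused nucleophile free at 2.5 min.

    nucleophile + acid set free ⇌ protonated nucleophile, settled at all times (K = 840 M⁻¹)
    electrophile + nucleophile → acid set free + target (k = 0.0350 M⁻¹ s⁻¹)
    acid set free + free base ⇌ salt of the base, settled at all times (K = 3.00 × 10⁵ M⁻¹)

The mean rate of the amber flask, 0.0664 M min⁻¹, lies above r_c, and at 2.50 min free base is down to 3.38% of its charge, beside 0.0210 M of protonated nucleophile. The neighbour flask with 0.27 M of nucleophile has a mean rate of 0.0452 M min⁻¹, below r_c, and keeps 25.5% of its free base and 99.2% of its unused nucleophile free.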